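(The numbers of this flask were drawn at random within sensible limits; no experiment stands behind them.)

- Time is the setting I must decide for the next charge: stop this flask at 30 s as planned, or leave it longer.

electrophile 20 mM; nucleophile 60.0 mM; buffer base 20.0 mM; buffer acid 2.00 mM; time 30 s

    electrophile + nucleophile → acid + product + leaving group (k1 = 2.7 L mol⁻¹ s⁻¹)
    protonated nucleophile ⇌ nucleophile + acid, settled at all times (K2 = 6.3 × 10⁻⁷ M)
    buffer acid ⇌ buffer base + acid, settled at all times (K3 = 5.0 × 10⁻⁶ M)
    electrophile ⇌ dormant form (K4 = 1.1, k4 = 0.026 s⁻¹)
    electrophile + leaving group ⇌ idle adduct A, settled at all times (K5 = 160 L mol⁻¹)
    electrophile + product ⇌ idle adduct B, settled at all times (K6 = 1600 L mol⁻¹)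

- acid is the free proton; pH is minus the decimal logarithm of its molar concentration
- in percentages every species weighs as the electrophile in it: one idle adduct B counts as two
- for product the idle adduct B is counted in
- for leaving group the idle adduct A is counted in
- what has gone from electrophile into another species counts as reacted, even if it can come back
- in an amount of product, one idle adduct B counts as one product
- run time (flask): 30 s

- part of the electrophile that has reacted at 30 s
- pH of the solution at 30 s

- I work with the fraction of free electrophile left, and I call the clock of the flask the half-life of free electrophile against the first step, ln(2) over the rate constant of that step times c(nucleophile); with c(nucleophile) held at its charge, a pseudo-first-order reckoning, the clock reads 4.28 s.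
- The forward half-life of the turning into dormant form is 27 s, longer than the clock, so I time the run on the first step, and 30 s holds 7.01 clock periods.
- The fraction left is then exp(-ln(2) times that count), or 0.775 %, so I reckon that 99.2 % of the electrophile has reacted and I would keep 30 s.
- My reckoning of the electrophile stops here, since the binding constant of idle adduct B times c(electrophile) at the start is 32, well above 1, and my clock does not follow electrophile that is held and later returned; I make no reckoning of the pH.
- The forecast differs from me on the part reacted, with 96.2 % (range 95 % to 97.2 %), on the ground that the electrophile is "rapidly tied up as adducts, mainly adduct B, as product accumulates", and it gives pH 6.69 (range 6.64 to 6.74).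
- This flask gives 96.1 % reacted and pH 6.70, both inside the forecast's ranges, and its free electrophile at 30.0 s is 3.90 %, more than my fraction left. With free nucleophile at 62 % of its charge at 30.0 s, the clock of this flask reads 6.87 s, still short against the run; in the neighbour flask with 15 mM of nucleophile, where 33 % of its charge is free and 79.9 % has reacted at the same time, it reads 52.7 s. This flask has not come to rest: at ten times the time, 99.4 % has reacted, free electrophile is 0.596 %, idle adduct B has fallen from 59.7 % to 26.8 %, and product, idle adduct B counted in, has risen from 53.7 % to 83.6 %.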